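**Retrosynthetic overview** (naphthoquinone numbering, side chain on C2; ring A = benzenoid ring, ring B = quinone ring)
1. The last bond made is the ester C–O between shikonin 14 and 3-acetoxy-3-methylbutanoic acid 17 (Steglich). Shikonin 14 comes from quinone 12 by debenzylation and desilylation.
2. The C1 carbonyl is the last ring oxygen installed: Teuber oxidation of 1-naphthol 11 (C4–OH, C1–H) gives 12.
3. Key disconnection: ring B is cut at C2=C3 and at C1–C8a. Aroyl sulfoxonium ylide 3 (ring A plus C4 and C3) and terminal alkyne 10 (C1, C2 and the whole side-chain skeleton with its stereocentre) are joined by a Cp*Rh-catalysed C–H activation/carbene [4+2] annulation.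
4. Enabling feature: the C4 carbonyl sits directly on ring A at C4a, C8a is the only free ortho C–H of that 2,5-dioxygenated benzoyl unit, C3 is an unsubstituted CH, and C1 needs only an oxygen para to the C4 oxygen. A 1-naphthol with H at C1 is therefore a full precursor of ring B.
5. Ring order: ring A is bought (methyl gentisate 1) and ring B is closed in step 8. The stereocentre is set before that by asymmetric transfer hydrogenation of ynone 7.

Key step: step 8

Assumption: compounds with the free 5,8-dihydroxy-1,4-naphthoquinone unit are drawn as the tautomer with the side chain on the quinone ring; the two tautomers interconvert fast and are one compound.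

**Route**

Step 1
Reactants: 1 methyl 2,5-dihydroxybenzoate
Product: 2 methyl 2,5-bis(benzyloxy)benzoate
Conditions: BnBr (2.5 equiv), K2CO3, DMF, 60 °C
Reagents that add atoms: benzyl bromide, BrCc1ccccc1
Why: Williamson ether synthesis in which both phenoxides are benzylated, the hydrogen-bonded 2-OH needing the raised temperature.

Step 2
Reactants: 2 methyl 2,5-bis(benzyloxy)benzoate
Product: 3 1-[2,5-bis(benzyloxy)phenyl]-2-[dimethyl(oxo)-λ6-sulfanylidene]ethan-1-one
Conditions: Me3S(O)I (3 equiv), KOtBu (3 equiv), THF, reflux; then 2, rt to 60 °C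
Reagents that add atoms: trimethylsulfoxonium iodide, C[S+](C)(C)=O.[I-]
Why: Acylation of dimethylsulfoxonium methylide (the Corey–Chaykovsky reagent used as a carbon nucleophile) by a methyl ester should give the stabilised β-keto sulfoxonium ylide, which does not react further, and the benzyl ethers are inert to the base.

Step 3
Reactants: 4 4-methylpent-3-enoic acid
Product: 6 N-methoxy-N,4-dimethylpent-3-enamide, via acyl imidazole 5 (not isolated)
Conditions: 1,1'-carbonyldiimidazole, CH2Cl2, rt; then MeNH(OMe)·HCl, rt
Reagents that add atoms: N,O-dimethylhydroxylamine hydrochloride, CNOC.Cl; 1,1'-carbonyldiimidazole, O=C(n1ccnc1)n1ccnc1 (its imidazolyl group stays only in intermediate 5)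
Why: Activation to the acyl imidazole and aminolysis is a standard Weinreb amide synthesis that needs no strong base, so the β,γ-alkene should stay out of conjugation.

Step 4
Reactants: 6 N-methoxy-N,4-dimethylpent-3-enamide
Product: 7 6-methyl-1-(trimethylsilyl)hept-5-en-1-yn-3-one
Conditions: Me3SiC≡CH, n-BuLi, THF, −78 °C; then 6, −78 to 0 °C; cold aq. NH4Cl
Reagents that add atoms: (trimethylsilyl)acetylene, C#C[Si](C)(C)C
Why: Weinreb ketone synthesis in which the lithium acetylide adds once and the chelated tetrahedral intermediate survives until the cold, weakly acidic quench, so neither over-addition nor base-induced alkene migration should occur.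

Step 5
Reactants: 7 6-methyl-1-(trimethylsilyl)hept-5-en-1-yn-3-one
Product: 8 (3R)-6-methyl-1-(trimethylsilyl)hept-5-en-1-yn-3-ol
Conditions: Ru[(R,R)-TsNCH(Ph)CH(Ph)NH](p-cymene) (1 mol %), i-PrOH, rt
Reagents that add atoms: none
Why: Noyori asymmetric transfer hydrogenation of an alkynyl ketone delivers hydride from the bifunctional Ru–H/N–H catalyst with the alkyne as the π-group, and by analogy with the known sense for alkynyl alkyl ketones the (R,R)-catalyst should give the (R)-carbinol under neutral conditions that spare the ynone and the β,γ-alkene.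

Step 6
Reactants: 8 (3R)-6-methyl-1-(trimethylsilyl)hept-5-en-1-yn-3-ol
Product: 9 (3R)-3-[(tert-butyldimethylsilyl)oxy]-6-methyl-1-(trimethylsilyl)hept-5-en-1-yne
Conditions: TBSCl, imidazole, DMF, rt
Reagents that add atoms: tert-butyldimethylsilyl chloride, CC(C)(C)[Si](C)(C)Cl
Why: Standard silylation of a secondary alcohol that reacts only at the O–H bond, so the configuration is kept and the oxygen becomes a poor leaving group for the key step.

Step 7
Reactants: 9 (3R)-3-[(tert-butyldimethylsilyl)oxy]-6-methyl-1-(trimethylsilyl)hept-5-en-1-yne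
Product: 10 (3R)-3-[(tert-butyldimethylsilyl)oxy]-6-methylhept-5-en-1-yne
Conditions: K2CO3 (cat.), MeOH, rt
Reagents that add atoms: none
Why: Base-catalysed methanolysis of the alkynyl C–Si bond is selective over the O–silyl ether and should give the terminal alkyne without touching the stereocentre.

Step 8
Reactants: 3 1-[2,5-bis(benzyloxy)phenyl]-2-[dimethyl(oxo)-λ6-sulfanylidene]ethan-1-one; 10 (3R)-3-[(tert-butyldimethylsilyl)oxy]-6-methylhept-5-en-1-yne
Product: 11 5,8-bis(benzyloxy)-3-[(1R)-1-[(tert-butyldimethylsilyl)oxy]-4-methylpent-3-en-1-yl]naphthalen-1-ol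
Conditions: [Cp*Rh(MeCN)3](SbF6)2 (5 mol %), Zn(OTf)2 (30 mol %), ClCH2CH2Cl, 80 °C, 10 (1.5 equiv) added slowly
Reagents that add atoms: none
Why: Proposed new method: the carbon-bound ylide of 3 should direct the cationic trivalent rhodium catalyst to cyclometalate the only free ortho C–H (the future C8a), alkyne 10 should insert into the Rh–aryl bond with the aryl carbon going to the unsubstituted alkyne carbon (future C1) and rhodium to the carbon bearing the silyloxyalkyl group (future C2), loss of DMSO from the bound ylide should give a rhodium carbene at the future C3, and migratory insertion of the alkenyl group into this carbene followed by protodemetalation and enolisation should give naphthol 11. The closest known reaction type is the annulation of aroyl sulfoxonium ylides with internal alkynes to 1-naphthols under cationic Cp*Rh catalysis, and what is new here is the terminal alkyne with a propargylic silyl ether and the C–H bond flanked by an alkoxy group. Ring B closes as a six-membered carbocycle by 1,1-migratory insertion inside the seven-membered rhodacycle, a formal [4+2] union of the four-atom unit C8a–C4a–C4–C3 with the two alkyne carbons, and aromatisation makes the closure irreversible. No stereocentre is formed, and the propargylic stereocentre of 10 is a spectator because the silyloxy group is a poor leaving group, which also suppresses β-oxygen elimination to an allene from the alkenyl rhodium intermediate and is the reason the ester is not carried through this step. The regioselectivity needed (side chain on C2, hydrogen on C1) is secured by the steric difference between hydrogen and the branched silyloxy carbon together with the neighbouring benzyloxy group, site selectivity by the blocked second ortho position, and chemoselectivity by the inertness of the trisubstituted alkene to insertion, while slow addition of 10 limits alkyne oligomerisation.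

Step 9
Reactants: 11 5,8-bis(benzyloxy)-3-[(1R)-1-[(tert-butyldimethylsilyl)oxy]-4-methylpent-3-en-1-yl]naphthalen-1-ol
Product: 12 5,8-bis(benzyloxy)-2-[(1R)-1-[(tert-butyldimethylsilyl)oxy]-4-methylpent-3-en-1-yl]naphthalene-1,4-dione
Conditions: ON(SO3K)2 (Fremy's salt, 2.5 equiv), aq. KH2PO4, acetone/H2O, rt
Reagents that add atoms: dipotassium nitrosodisulfonate, [K+].[K+].[O]N(S(=O)(=O)[O-])S(=O)(=O)[O-]
Why: Teuber oxidation in which the nitrosodisulfonate radical abstracts the phenolic hydrogen and a second equivalent couples at the free para position (C1), giving the para-quinone after loss of imidodisulfonate, while ethers, silyl ether and alkene are inert to this one-electron oxidant.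

Step 10
Reactants: 12 5,8-bis(benzyloxy)-2-[(1R)-1-[(tert-butyldimethylsilyl)oxy]-4-methylpent-3-en-1-yl]naphthalene-1,4-dione
Product: 13 2-[(1R)-1-[(tert-butyldimethylsilyl)oxy]-4-methylpent-3-en-1-yl]-5,8-dihydroxynaphthalene-1,4-dione
Conditions: MgBr2·OEt2 (5 equiv), toluene/Et2O, 60 °C; dilute aq. HCl work-up
Reagents that add atoms: none
Why: Chelation-assisted debenzylation in which magnesium binds between each quinone carbonyl and the neighbouring benzyloxy oxygen (a benzyl ether ortho to a carbonyl group) and bromide removes the benzyl group by SN2, a known selective cleavage that should leave the alkyl silyl ether, the alkene and the stereocentre alone.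

Step 11
Reactants: 13 2-[(1R)-1-[(tert-butyldimethylsilyl)oxy]-4-methylpent-3-en-1-yl]-5,8-dihydroxynaphthalene-1,4-dione
Product: 14 shikonin, 5,8-dihydroxy-2-[(1R)-1-hydroxy-4-methylpent-3-en-1-yl]naphthalene-1,4-dione
Conditions: HF·pyridine, pyridine/THF, 0 °C to rt
Reagents that add atoms: none
Why: Fluoride-mediated Si–O cleavage with buffered HF·pyridine avoids both the basic conditions that degrade naphthazarins and the strong acid that could cyclise the alcohol onto the prenyl alkene, and the C–O bond of the stereocentre is not broken.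

Step 12
Reactants: 15 3-hydroxy-3-methylbutanoic acid
Product: 17 3-acetoxy-3-methylbutanoic acid, via mixed anhydride 16 (not isolated)
Conditions: Ac2O (3 equiv), DMAP (cat.), pyridine, CH2Cl2, 0 °C to rt; then H2O/THF, rt
Reagents that add atoms: acetic anhydride, CC(=O)OC(C)=O; water, O
Why: DMAP-catalysed acetylation of the tertiary alcohol with excess anhydride, in which the carboxyl group is acetylated in passing to the mixed anhydride that water hydrolyses on work-up.

Step 13
Reactants: 14 shikonin; 17 3-acetoxy-3-methylbutanoic acid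
Product: 18 (1R)-1-(5,8-dihydroxy-1,4-dioxo-1,4-dihydronaphthalen-2-yl)-4-methylpent-3-en-1-yl 3-acetoxy-3-methylbutanoate
Conditions: DCC (1.5 equiv), DMAP (0.3 equiv), CH2Cl2, 0 °C to rt, dark
Reagents that add atoms: none
Why: Steglich esterification in which the side-chain secondary alcohol, the only hydroxyl not locked in a hydrogen bond to a quinone carbonyl, should be acylated selectively with retention because the C–O bond of the stereocentre is untouched.

**Compound list**
1 | methyl 2,5-dihydroxybenzoate | COC(=O)c1cc(O)ccc1O | starting material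
2 | methyl 2,5-bis(benzyloxy)benzoate | COC(=O)c1cc(OCc2ccccc2)ccc1OCc1ccccc1 | intermediate
3 | 1-[2,5-bis(benzyloxy)phenyl]-2-[dimethyl(oxo)-λ6-sulfanylidene]ethan-1-one | CS(C)(=O)=CC(=O)c1cc(OCc2ccccc2)ccc1OCc1ccccc1 | intermediate
4 | 4-methylpent-3-enoic acid | CC(C)=CCC(=O)O | starting material
5 | 1-(1H-imidazol-1-yl)-4-methylpent-3-en-1-one (acyl imidazole, formed in the flask) | CC(C)=CCC(=O)n1ccnc1 | intermediate
6 | N-methoxy-N,4-dimethylpent-3-enamide | CC(C)=CCC(=O)N(C)OC | intermediate
7 | 6-methyl-1-(trimethylsilyl)hept-5-en-1-yn-3-one | CC(C)=CCC(=O)C#C[Si](C)(C)C | intermediate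
8 | (3R)-6-methyl-1-(trimethylsilyl)hept-5-en-1-yn-3-ol | CC(C)=CC[C@@H](O)C#C[Si](C)(C)C | intermediate
9 | (3R)-3-[(tert-butyldimethylsilyl)oxy]-6-methyl-1-(trimethylsilyl)hept-5-en-1-yne | CC(C)=CC[C@@H](O[Si](C)(C)C(C)(C)C)C#C[Si](C)(C)C | intermediate
10 | (3R)-3-[(tert-butyldimethylsilyl)oxy]-6-methylhept-5-en-1-yne | CC(C)=CC[C@@H](O[Si](C)(C)C(C)(C)C)C#C | intermediate
11 | 5,8-bis(benzyloxy)-3-[(1R)-1-[(tert-butyldimethylsilyl)oxy]-4-methylpent-3-en-1-yl]naphthalen-1-ol | CC(C)=CC[C@@H](O[Si](C)(C)C(C)(C)C)c1cc(O)c2c(OCc3ccccc3)ccc(OCc3ccccc3)c2c1 | intermediate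
12 | 5,8-bis(benzyloxy)-2-[(1R)-1-[(tert-butyldimethylsilyl)oxy]-4-methylpent-3-en-1-yl]naphthalene-1,4-dione | CC(C)=CC[C@@H](O[Si](C)(C)C(C)(C)C)C1=CC(=O)c2c(OCc3ccccc3)ccc(OCc3ccccc3)c2C1=O | intermediate
13 | 2-[(1R)-1-[(tert-butyldimethylsilyl)oxy]-4-methylpent-3-en-1-yl]-5,8-dihydroxynaphthalene-1,4-dione | CC(C)=CC[C@@H](O[Si](C)(C)C(C)(C)C)C1=CC(=O)c2c(O)ccc(O)c2C1=O | intermediate
14 | shikonin, 5,8-dihydroxy-2-[(1R)-1-hydroxy-4-methylpent-3-en-1-yl]naphthalene-1,4-dione | CC(C)=CC[C@@H](O)C1=CC(=O)c2c(O)ccc(O)c2C1=O | intermediate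
15 | 3-hydroxy-3-methylbutanoic acid | CC(C)(O)CC(=O)O | starting material
16 | acetic 3-acetoxy-3-methylbutanoic anhydride (mixed anhydride, formed in the flask) | CC(=O)OC(C)(C)CC(=O)OC(C)=O | intermediate
17 | 3-acetoxy-3-methylbutanoic acid | CC(=O)OC(C)(C)CC(=O)O | intermediate
18 | (1R)-1-(5,8-dihydroxy-1,4-dioxo-1,4-dihydronaphthalen-2-yl)-4-methylpent-3-en-1-yl 3-acetoxy-3-methylbutanoate | CC(=O)OC(C)(C)CC(=O)O[C@H](CC=C(C)C)C1=CC(=O)c2c(O)ccc(O)c2C1=O | target

**Step count**
Total: 13 steps. Longest linear sequence: 10 steps (steps 3 to 11 and step 13, from acid 4 to target 18).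

**Steps most likely to fail**

1. Step 8 (proposed new method). The cyclometalation at the C–H bond flanked by a benzyloxy group may be slow. The terminal alkyne may oligomerise or form an acetylide instead of inserting, or insert with the opposite orientation. The ylide may also couple with itself as a carbene source. The fallback uses known chemistry only (Dötz benzannulation and oxidative demethylation); it sets out from alkyne 10 and comes back at quinone 12. 2-Bromobenzene-1,4-diol F1 (bought) would be benzylated (BnBr, K2CO3, DMF) to 1,4-bis(benzyloxy)-2-bromobenzene F2. Bromine–lithium exchange (n-BuLi, THF, −78 °C) would give [2,5-bis(benzyloxy)phenyl]lithium F3, which adds to Cr(CO)6 to give lithium acylchromate F4, and O-methylation with Me3OBF4 would give the pentacarbonylchromium methoxycarbene complex F5. Heating F5 with 10 in THF at 50–60 °C should give, with the alkyne substituent next to the new phenol as is usual for terminal alkynes, 4-methoxy-1-naphthol F6. Oxidation of crude F6 with (NH4)2Ce(NO3)6 in MeCN/H2O at 0 °C should give 12.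

2. Step 10. The ether cleavage may stop after one benzyl group, or the temperature needed may cost the silyl ether or add HBr to the prenyl alkene. The fallback replaces Lewis-acid cleavage by an oxidative unmasking; it sets out from 12 and comes back at 13. Reduction of 12 with Na2S2O4 (EtOAc/H2O) would give hydroquinone F7, acetylated without isolation (Ac2O, pyridine, DMAP) to diacetate F8. (NH4)2Ce(NO3)6 in MeCN/H2O at 0 °C should then oxidise the electron-rich bis(benzyloxy) ring to the quinone with loss of benzyl alcohol, giving quinone diacetate F9. Methanolysis of the two aryl acetates (K2CO3 cat., MeOH, 0 °C, argon) should give 13, since the naphthazarin tautomers are one compound.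

3. Step 13. Acyl transfer to the alcohol may lose out to N-acylurea formation, to acylation of the chelated phenols under forcing conditions, or to β-elimination of acetic acid from the activated acid. The fallback changes the order of events so that no free phenol is present during esterification; it sets out from 12 and comes back at 18. Desilylation of 12 (HF·pyridine, THF) would give di-O-benzyl alcohol F10. Esterification with excess 17 (DCC, DMAP, CH2Cl2) would give di-O-benzyl ester F11. Debenzylation with MgBr2·OEt2 as in step 10 should then give 18.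

Further compounds
F1 | step 8 | 2-bromobenzene-1,4-diol (bought) | Oc1ccc(O)c(Br)c1
F2 | step 8 | 1,4-bis(benzyloxy)-2-bromobenzene | Brc1cc(OCc2ccccc2)ccc1OCc1ccccc1
F3 | step 8 | [2,5-bis(benzyloxy)phenyl]lithium | [Li]c1cc(OCc2ccccc2)ccc1OCc1ccccc1
F4 | step 8 | lithium pentacarbonyl{[2,5-bis(benzyloxy)phenyl](oxido)methylidene}chromate | [Li+].[O-]C(c1cc(OCc2ccccc2)ccc1OCc1ccccc1)=[Cr](=C=O)(=C=O)(=C=O)(=C=O)=C=O
F5 | step 8 | pentacarbonyl{[2,5-bis(benzyloxy)phenyl](methoxy)methylidene}chromium | COC(c1cc(OCc2ccccc2)ccc1OCc1ccccc1)=[Cr](=C=O)(=C=O)(=C=O)(=C=O)=C=O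
F6 | step 8 | 5,8-bis(benzyloxy)-2-[(1R)-1-[(tert-butyldimethylsilyl)oxy]-4-methylpent-3-en-1-yl]-4-methoxynaphthalen-1-ol | CC(C)=CC[C@@H](O[Si](C)(C)C(C)(C)C)c1cc(OC)c2c(OCc3ccccc3)ccc(OCc3ccccc3)c2c1O
F7 | step 10 | 5,8-bis(benzyloxy)-2-[(1R)-1-[(tert-butyldimethylsilyl)oxy]-4-methylpent-3-en-1-yl]naphthalene-1,4-diol | CC(C)=CC[C@@H](O[Si](C)(C)C(C)(C)C)c1cc(O)c2c(OCc3ccccc3)ccc(OCc3ccccc3)c2c1O
F8 | step 10 | 5,8-bis(benzyloxy)-2-[(1R)-1-[(tert-butyldimethylsilyl)oxy]-4-methylpent-3-en-1-yl]naphthalene-1,4-diyl diacetate | CC(C)=CC[C@@H](O[Si](C)(C)C(C)(C)C)c1cc(OC(C)=O)c2c(OCc3ccccc3)ccc(OCc3ccccc3)c2c1OC(C)=O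
F9 | step 10 | 2-[(1R)-1-[(tert-butyldimethylsilyl)oxy]-4-methylpent-3-en-1-yl]-5,8-dioxo-5,8-dihydronaphthalene-1,4-diyl diacetate | CC(C)=CC[C@@H](O[Si](C)(C)C(C)(C)C)c1cc(OC(C)=O)c2C(=O)C=CC(=O)c2c1OC(C)=O
F10 | step 13 | 5,8-bis(benzyloxy)-2-[(1R)-1-hydroxy-4-methylpent-3-en-1-yl]naphthalene-1,4-dione | CC(C)=CC[C@@H](O)C1=CC(=O)c2c(OCc3ccccc3)ccc(OCc3ccccc3)c2C1=O
F11 | step 13 | (1R)-1-[5,8-bis(benzyloxy)-1,4-dioxo-1,4-dihydronaphthalen-2-yl]-4-methylpent-3-en-1-yl 3-acetoxy-3-methylbutanoate | CC(=O)OC(C)(C)CC(=O)O[C@H](CC=C(C)C)C1=CC(=O)c2c(OCc3ccccc3)ccc(OCc3ccccc3)c2C1=O
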